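Assumption: positions are given in labdane numbering (C1–C20; β is the face of the C10 methyl, α the opposite face). The target SMILES is read as (5S,7R,8S,9S,10S,13S).

## Retrosynthetic overview
1. Target 29 comes from spiro-oxetane 27. One CH is inserted into an oxetane C–O bond, which makes the dihydrofuran (last ring formed) and sets C13.
2. 27 comes from Δ6-8-enone 20: methyl addition at C8, oxidation of C6=C7 to a diosphenol acetate, then hydride at C7 with O→O acetyl shift.
3. 20 comes from alkynediol 17. Gold hydroalkoxylation closes the oxolane, and an oxocarbenium semipinacol ring expansion (C10 moves from C8 to C9) turns the cyclopentenol into ring B.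
4. 17 comes from hydrindenone 11 and alkyne 15. Alkyne 15 is made from oxetan-3-one and propargyl bromide.
5. 11 comes from the (S)-Hajos–Parrish ketone, itself made from 2-methylcyclopentane-1,3-dione and methyl vinyl ketone. Ring order: A, then oxolane with B, then dihydrofuran.

## Route

Step 1
Reactants: 1 2-methylcyclopentane-1,3-dione; 2 methyl vinyl ketone
Product: 3 2-methyl-2-(3-oxobutyl)cyclopentane-1,3-dione
Conditions: H2O, AcOH (cat.), 70 °C
Reagents that add atoms: none
Why: Michael addition of the acidic 2-alkyl-1,3-dione to the enone stops at the mono-adduct because the product has no acidic C–H between the carbonyls; no stereocentre is formed.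

Step 2
Reactants: 3 2-methyl-2-(3-oxobutyl)cyclopentane-1,3-dione
Product: 5 (S)-Hajos–Parrish ketone [(7aS)-7a-methyl-2,3,7,7a-tetrahydro-1H-indene-1,5(6H)-dione], via Hajos ketol 4 (not isolated)
Conditions: (S)-proline (3 mol %), DMF, 16–20 °C; then H2SO4 (cat.), DMF, 95 °C; recrystallise
Reagents that add atoms: none
Why: In the Hajos–Parrish–Eder–Sauer–Wiechert reaction the proline enamine attacks one of the two enantiotopic ring carbonyls (desymmetrising aldol), which sets C10 as S, and acid then dehydrates the ketol.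

Step 3
Reactants: 5 (S)-Hajos–Parrish ketone
Product: 6 C8 ethylene ketal of 5 [(7aS)-1,1-ethylenedioxy-7a-methyl-1,2,3,6,7,7a-hexahydro-5H-inden-5-one]
Conditions: TMSOCH2CH2OTMS, TMSOTf (5 mol %), CH2Cl2, −78 °C
Reagents that add atoms: 1,2-bis(trimethylsilyloxy)ethane C[Si](C)(C)OCCO[Si](C)(C)C
Why: Noyori ketalisation under kinetic control takes the saturated cyclopentanone and leaves the less electrophilic enone; no stereocentre is touched.

Step 4
Reactants: 6 C8 ethylene ketal of 5
Product: 8 (7aS)-1,1-ethylenedioxy-4,4,7a-trimethyl-1,2,4,6,7,7a-hexahydro-5H-inden-5-one (C5=C6 alkene), via monomethyl ketone 7 (not isolated)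
Conditions: KOt-Bu (3 equiv), t-BuOH–THF, rt; MeI (4 equiv), 0 °C → rt
Reagents that add atoms: iodomethane CI
Why: Deconjugative double α-alkylation of the extended dienolate puts both methyls on C4 and locks the alkene at C5=C6, while the ketal blocks enolisation at C7.

Step 5
Reactants: 8 4,4-dimethyl keto ketal
Product: 11 (7aS)-4,4,7a-trimethyl-2,4,5,6,7,7a-hexahydro-1H-inden-1-one, via hydrazone 9 (not isolated), via deoxygenated ketal 10 (not isolated)
Conditions: N2H4·H2O, KOH, diethylene glycol, 130 → 205 °C; crude, then p-TsOH·H2O (10 mol %), acetone–H2O, rt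
Reagents that add atoms: water O
Why: Wolff–Kishner reduction (Huang-Minlon) removes the hindered C3 carbonyl under base that the ketal and alkene tolerate, and mild ketal hydrolysis then frees the C8 ketone because γ-protonation at the hindered C5 (which would conjugate the alkene) is slow.

Step 6
Reactants: 12 oxetan-3-one; 13 propargyl bromide
Product: 15 3-(prop-2-yn-1-yl)oxetan-3-ol, via allenylzinc bromide 14 (not isolated)
Conditions: Zn dust, THF, 0 °C → rt; aq. work-up
Reagents that add atoms: none
Why: In this zinc Barbier propargylation the allenylzinc species adds through its γ-carbon (SE2′) to the strained, electrophilic ketone and gives the homopropargylic alcohol; no stereocentre is formed.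

Step 7
Reactants: 11 hydrindenone; 15 3-(prop-2-yn-1-yl)oxetan-3-ol
Product: 17 (1R,7aS)-1-[3-(3-hydroxyoxetan-3-yl)prop-1-yn-1-yl]-4,4,7a-trimethyl-2,4,5,6,7,7a-hexahydro-1H-inden-1-ol (OH cis to the angular methyl), via cerium acetylide 16 (not isolated)
Conditions: 15, n-BuLi (2.05 equiv), THF, −78 °C; CeCl3 (anhydrous, 1.1 equiv); then 11, −78 °C; aq. work-up
Reagents that add atoms: none
Why: Organocerium 1,2-addition has low enough basicity to avoid enolising the doubly activated C7–H, and attack opposite the angular methyl (as with 17-keto steroids) gives the 8β-carbinol, whose configuration controls the next step.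

Step 8
Reactants: 17 alkynediol
Product: 20 9α,13:14,16-diepoxy-15,17-dinorlabd-6-en-8-one (5α-H; 10β-Me; C13 spiro to the oxetane), via spiro enol ether 18 (not isolated), via deconjugated enone 19 (not isolated)
Conditions: (Ph3P)AuNTf2 (3 mol %), 4 Å MS, CH2Cl2, 0 °C; then CSA (20 mol %), rt; then DBU (1 equiv), rt
Reagents that add atoms: none
Why: Gold(I) 5-endo-dig hydroalkoxylation gives dihydrofuran 18, C11 protonation gives an oxocarbenium ion next to the carbinol, and an oxonium-initiated semipinacol 1,2-shift of the more substituted allylic C10 from C8 to C9 (D-homoannulation-type cyclopentanol-to-cyclohexanone expansion) forms ring B with retention at C10; C9 is set by the rotamer with C=O+ anti to C–OH (dipole and size), which places O9 axial (α) and C11 equatorial, and DBU then conjugates the enone with thermodynamic 5α-protonation.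

Step 9
Reactants: 20 Δ6-8-enone
Product: 21 9α,13:14,16-diepoxy-15-norlabd-6-en-8β-ol (8α-methyl)
Conditions: MeLi, CeCl3 (anhydrous), THF, −78 °C; aq. work-up
Reagents that add atoms: methyllithium [Li]C
Why: Organocerium 1,2-addition delivers methyl along the equatorial α trajectory, because the β face of C8 is closed by the syn-axial C10 methyl and Ce can bind the 9α-ether oxygen, which sets C8 as 8α-Me/8β-OH.

Step 10
Reactants: 21 tertiary allylic alcohol
Product: 22 9α,13:14,16-diepoxy-15-norlabdane-6α,7α,8β-triol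
Conditions: OsO4 (5 mol %), NMO, acetone–H2O, rt
Reagents that add atoms: osmium tetroxide (catalytic O carrier) O=[Os](=O)(=O)=O; N-methylmorpholine N-oxide C[N+]1([O-])CCOCC1; water O
Why: Upjohn syn-dihydroxylation occurs on the α face, anti to the 8β-OH and the axial methyls; both new carbinol centres are erased in step 11, so facial selectivity is not critical.

Step 11
Reactants: 22 triol
Product: 25 6-acetoxy-9α,13:14,16-diepoxy-8β-hydroxy-15-norlabd-5-en-7-one (diosphenol acetate), via 6,7-dione 23 (not isolated), via diosphenol 24 (not isolated)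
Conditions: (COCl)2, DMSO, CH2Cl2, −78 °C; Et3N, −78 → 0 °C; then Ac2O (1.2 equiv), DMAP (cat.), 0 °C → rt
Reagents that add atoms: acetic anhydride CC(=O)OC(C)=O
Why: Swern oxidation takes both secondary alcohols to the α-diketone without C–C cleavage, the dione can enolise only through C5–H, and the acidic enol OH is esterified in preference to the hindered tertiary 8-OH.

Step 12
Reactants: 25 diosphenol acetate
Product: 27 7β-acetoxy-9α,13:14,16-diepoxy-8β-hydroxy-15-norlabdan-6-one, via allylic alcohol 26 (not isolated)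
Conditions: NaBH4, CeCl3·7H2O, MeOH–THF, −78 °C; crude, then Et3N, DMAP (10 mol %), CH2Cl2, rt
Reagents that add atoms: none
Why: Luche 1,2-reduction adds hydride to C7 from the α face (axial attack, anti to the perpendicular C8–O bond, polar Felkin–Anh) to give the 7β-alcohol, a base-catalysed O→O acyl migration from the enol acetate releases the C6 enol, and this ketonises by α-protonation at C5; equatorial 7β-OAc and 5α-H are also the thermodynamic epimers, so minor isomers converge.

Step 13
Reactants: 27 spiro-oxetane keto acetate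
Product: 29 (13S)-7β-acetoxy-9α,13:15,16-diepoxy-8β-hydroxylabd-14-en-6-one (target CNP0284584.1), via sulfone 28 (not isolated)
Conditions: [Cu(MeCN)4]PF6 (5 mol %), t-Bu-box (6 mol %, antipode chosen for the 13S configuration), TsCHN2 (1.5 equiv, syringe pump), 4 Å MS, CH2Cl2, 0 °C → rt; then Et3N (3 equiv), 40 °C; Et3N-deactivated silica
Reagents that add atoms: tosyldiazomethane Cc1ccc(cc1)S(=O)(=O)C=[N+]=[N-]
Why: Proposed new method: a chiral Cu(I) sulfonylcarbene is captured by the oxetane oxygen, the most Lewis-basic and accessible oxygen (the oxolane O lies between two quaternary carbons and the axial 8-OH is shielded); the copper-bound oxonium ylide undergoes a strain-driven stepwise [1,2]-Stevens shift of one of the two diastereotopic CH2–O bonds to give 2-sulfonyl-tetrahydrofuran 28; the ligand decides which C–O bond aligns with the C–Cu bond and so sets C13 (ligand antipode to be matched by experiment, C15 configuration irrelevant); Et3N-induced loss of sulfinate can only go toward C14 because C13 is quaternary; the closest known reaction types are Cu- or Rh-catalysed oxetane-to-tetrahydrofuran ring expansion with diazo esters and base elimination of sulfinic acid from 2-sulfonyl cyclic ethers, and what is new is the traceless CH donor and the desymmetrisation of a 3,3-disubstituted oxetane.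

## Compound list
1 | 2-methylcyclopentane-1,3-dione | CC1C(=O)CCC1=O | starting material
2 | methyl vinyl ketone | CC(=O)C=C | starting material
3 | 2-methyl-2-(3-oxobutyl)cyclopentane-1,3-dione | CC(=O)CCC1(C)C(=O)CCC1=O | intermediate
4 | Hajos ketol, (3aS,7aS)-3a-hydroxy-7a-methylhexahydro-1H-indene-1,5(4H)-dione | C[C@]12CCC(=O)C[C@@]1(O)CCC2=O | intermediate
5 | (S)-Hajos–Parrish ketone | C[C@]12CCC(=O)C=C1CCC2=O | intermediate
6 | C8 ethylene ketal of 5 | C[C@]12CCC(=O)C=C1CCC23OCCO3 | intermediate
7 | 4-monomethyl β,γ-unsaturated keto ketal (C4 epimers) | C[C@]12CCC(=O)C(C)C1=CCC23OCCO3 | intermediate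
8 | 4,4-dimethyl β,γ-unsaturated keto ketal | C[C@]12CCC(=O)C(C)(C)C1=CCC23OCCO3 | intermediate
9 | C3 hydrazone of 8 | C[C@]12CCC(=NN)C(C)(C)C1=CCC23OCCO3 | intermediate
10 | C3-deoxygenated ketal | C[C@]12CCCC(C)(C)C1=CCC23OCCO3 | intermediate
11 | (7aS)-4,4,7a-trimethyl-2,4,5,6,7,7a-hexahydro-1H-inden-1-one | C[C@]12CCCC(C)(C)C1=CCC2=O | intermediate
12 | oxetan-3-one | O=C1COC1 | starting material
13 | propargyl bromide | C#CCBr | starting material
14 | allenylzinc bromide | C=C=C[Zn]Br | intermediate
15 | 3-(prop-2-yn-1-yl)oxetan-3-ol | C#CCC1(O)COC1 | intermediate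
16 | O-lithio C-dichlorocerio acetylide of 15 | [Li]OC1(CC#C[Ce](Cl)Cl)COC1 | intermediate
17 | (1R,7aS)-alkynediol (8β-OH) | C[C@]12CCCC(C)(C)C1=CC[C@@]2(O)C#CCC3(O)COC3 | intermediate
18 | (1S,7aS)-1-(2,5-dioxaspiro[3.4]oct-6-en-6-yl)-4,4,7a-trimethyl-2,4,5,6,7,7a-hexahydro-1H-inden-1-ol | C[C@]12CCCC(C)(C)C1=CC[C@@]2(O)C3=CCC4(COC4)O3 | intermediate
19 | 9α,13:14,16-diepoxy-15,17-dinorlabd-5-en-8-one | O=C1CC=C2C(C)(C)CCC[C@]2(C)[C@@]13CCC4(COC4)O3 | intermediate
20 | 9α,13:14,16-diepoxy-15,17-dinorlabd-6-en-8-one | O=C1C=C[C@H]2C(C)(C)CCC[C@]2(C)[C@@]13CCC4(COC4)O3 | intermediate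
21 | 9α,13:14,16-diepoxy-15-norlabd-6-en-8β-ol | C1=C[C@H]2C(C)(C)CCC[C@]2(C)[C@@]2(CCC3(COC3)O2)[C@@]1(C)O | intermediate
22 | 9α,13:14,16-diepoxy-15-norlabdane-6α,7α,8β-triol | O[C@@H]1[C@H](O)[C@H]2C(C)(C)CCC[C@]2(C)[C@@]2(CCC3(COC3)O2)[C@@]1(C)O | intermediate
23 | 9α,13:14,16-diepoxy-8β-hydroxy-15-norlabdane-6,7-dione | O=C1C(=O)[C@H]2C(C)(C)CCC[C@]2(C)[C@@]2(CCC3(COC3)O2)[C@@]1(C)O | intermediate
24 | 9α,13:14,16-diepoxy-6,8β-dihydroxy-15-norlabd-5-en-7-one | O=C1C(O)=C2C(C)(C)CCC[C@]2(C)[C@@]2(CCC3(COC3)O2)[C@@]1(C)O | intermediate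
25 | 6-acetoxy-9α,13:14,16-diepoxy-8β-hydroxy-15-norlabd-5-en-7-one | O=C1C(OC(C)=O)=C2C(C)(C)CCC[C@]2(C)[C@@]2(CCC3(COC3)O2)[C@@]1(C)O | intermediate
26 | 6-acetoxy-9α,13:14,16-diepoxy-15-norlabd-5-ene-7β,8β-diol | O[C@H]1C(OC(C)=O)=C2C(C)(C)CCC[C@]2(C)[C@@]2(CCC3(COC3)O2)[C@@]1(C)O | intermediate
27 | 7β-acetoxy-9α,13:14,16-diepoxy-8β-hydroxy-15-norlabdan-6-one | CC(=O)O[C@H]1C(=O)[C@H]2C(C)(C)CCC[C@]2(C)[C@@]2(CCC3(COC3)O2)[C@@]1(C)O | intermediate
28 | (13S)-7β-acetoxy-9α,13:15,16-diepoxy-8β-hydroxy-15-tosyllabdan-6-one (C15 epimers) | CC(=O)O[C@H]1C(=O)[C@H]2C(C)(C)CCC[C@]2(C)[C@@]2(CC[C@@]3(CC(OC3)S(=O)(=O)c4ccc(C)cc4)O2)[C@@]1(C)O | intermediate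
29 | (5S,7R,8S,9S,10S,13S)-7β-acetoxy-9α,13:15,16-diepoxy-8β-hydroxylabd-14-en-6-one | CC(=O)O[C@H]1C(=O)[C@H]2C(C)(C)CCC[C@]2(C)[C@@]2(CC[C@@]3(C=COC3)O2)[C@@]1(C)O | target

## Step count and risks
Total steps: 13. Longest linear sequence: 12 (steps 1–5 and 7–13).

**1. Step 13 (the proposed new step).**
- Risks: O–H insertion at the 8-OH, or poor choice between the two oxetane CH2 groups.
- Fallback (known chemistry): it sets out from 27 and comes back at 29.
- A chiral squaramide hydrogen-bond-donor catalyst with TMSBr opens the oxetane diastereotopos-selectively to the 14-bromo-16-silyl ether F1.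
- Tin-hydride radical carbonylation (Bu3SnH, AIBN, CO 80 atm, benzene, 80 °C) converts the neopentyl bromide into the 15-aldehyde F2.
- Citric acid in MeOH removes the TMS group, and the freed C16 alcohol closes onto the aldehyde to give the 15-lactol F3.
- MsCl/Et3N forms the anomeric 15-mesylate F4, which eliminates in the flask toward C14 to give 29.

**2. Step 8 (hydroalkoxylation and semipinacol ring expansion).**
- Risks: dehydration of the carbinol, sluggish five-to-six expansion, or C7 migration.
- Fallback: it sets out from 17 and comes back at 19, which DBU converts to 20 as in step 8.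
- The gold stage is quenched with Et3N and 18 is isolated.
- Reversible protonation is replaced by irreversible halonium activation: NBS with propylene oxide in CH2Cl2 at −78 °C triggers a bromonium-initiated semipinacol shift to the 11-bromo ring-expanded ketone F5.
- Bu3SnH/AIBN removes the bromine to give 19.

**3. Step 12 (reduction and acyl shift).**
- Risks: solvolysis of the enol acetate, incomplete migration, or over-reduction.
- Fallback: it sets out from 25 and comes back at 27.
- After the Luche reduction to 26, the enol acetate is cleaved deliberately with K2CO3/MeOH at 0 °C to give the 7β-hydroxy-6-ketone F6.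
- Intermolecular acetylation (Ac2O, pyridine, rt) touches only the secondary 7β-OH and gives 27.

## Further compounds
F1 | step 13 | 7β-acetoxy-14-bromo-9α,13-epoxy-8β-hydroxy-16-(trimethylsilyloxy)-15-norlabdan-6-one (C13 arranged as in 29) | CC(=O)O[C@H]1C(=O)[C@H]2C(C)(C)CCC[C@]2(C)[C@@]2(CC[C@](CBr)(CO[Si](C)(C)C)O2)[C@@]1(C)O
F2 | step 13 | 7β-acetoxy-9α,13-epoxy-8β-hydroxy-6-oxo-16-(trimethylsilyloxy)labdan-15-al | CC(=O)O[C@H]1C(=O)[C@H]2C(C)(C)CCC[C@]2(C)[C@@]2(CC[C@](CC=O)(CO[Si](C)(C)C)O2)[C@@]1(C)O
F3 | step 13 | 7β-acetoxy-9α,13:15,16-diepoxy-8β,15-dihydroxylabdan-6-one (lactol, C15 epimers) | CC(=O)O[C@H]1C(=O)[C@H]2C(C)(C)CCC[C@]2(C)[C@@]2(CC[C@@]3(CC(O)OC3)O2)[C@@]1(C)O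
F4 | step 13 | 15-O-mesylate of F3 | CC(=O)O[C@H]1C(=O)[C@H]2C(C)(C)CCC[C@]2(C)[C@@]2(CC[C@@]3(CC(OS(C)(=O)=O)OC3)O2)[C@@]1(C)O
F5 | step 8 | 11-bromo-9α,13:14,16-diepoxy-15,17-dinorlabd-5-en-8-one (C11 epimers) | O=C1CC=C2C(C)(C)CCC[C@]2(C)[C@@]13C(Br)CC4(COC4)O3
F6 | step 12 | 9α,13:14,16-diepoxy-7β,8β-dihydroxy-15-norlabdan-6-one | O[C@H]1C(=O)[C@H]2C(C)(C)CCC[C@]2(C)[C@@]2(CCC3(COC3)O2)[C@@]1(C)O
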